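**Retrosynthetic overview**
1. Target 24 ⇐ diol 22 (both angelates put on last) ⇐ epoxy ketone 21 ⇐ (Z)-enone 20 by nucleophilic epoxidation.
2. Key step: 10-membered carbocycle 20 ⇐ 12-membered (Z)-enoate macrolactone 18 by lactone methylenation and Claisen ring contraction (makes C7–C8, the C9 ketone, the isopropenyl group and the C7 centre in one operation).
3. Macrolactone ⇐ seco acid 16 (Mitsunobu) ⇐ cis-epoxy aldehyde 14 (C1–C6, C9, C10, C14, C15) + vinyl iodide 3 (C7, C11–C13) by a Nozaki–Hiyama–Kishi coupling that sets C6.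
4. 14 ⇐ butenolide 4: the ring fixes 4Z, allylboration sets C3, OH-directed epoxidation sets C4/C5, Still–Gennari olefination sets 1(10)Z.
5. Ring order: C4–C5 oxirane, then 12-membered lactone, then 10-membered carbocycle (ring contraction), then C1–C10 oxirane.

Assumption: germacrane numbering of the target is used for all intermediates (C7 carries the isopropenyl group; C9 is the ketone carbon; C14 sits on C10; C15 on C4), and compounds 1, 4, 12, 23 and the named reagents are bought.

**Route**

Step 1
Reactants: 1 prop-2-yn-1-ol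
Product: 3 (2E)-3-iodo-2-methylprop-2-en-1-ol, via alkenylalane 2 (not isolated)
Conditions: Me3Al (3 equiv), Cp2ZrCl2 (0.25 equiv), CH2Cl2, 0 °C to rt; then I2, THF, −30 to 0 °C; aq. K2CO3
Reagents that add atoms: trimethylaluminium, C[Al](C)C; iodine, II
Why: Negishi zirconium-catalysed carboalumination adds CH3 and Al syn across the alkyne with Al at the terminus, and iodinolysis with retention gives only the E vinyl iodide.

Step 2
Reactants: 4 3-methylfuran-2(5H)-one
Product: 5 3-methyl-2,5-dihydrofuran-2-ol (lactol; used crude at once)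
Conditions: i-Bu2AlH (1.05 equiv), CH2Cl2, −78 °C; cold aq. potassium sodium tartrate
Reagents that add atoms: none
Why: Partial reduction of a lactone with i-Bu2AlH stops at the aluminium lactolate at −78 °C, and the ring keeps the future C4=C5 bond Z; neutral work-up avoids dehydration to 3-methylfuran.

Step 3
Reactants: 5 3-methyl-2,5-dihydrofuran-2-ol
Product: 7 (2Z,4S)-3-methylhepta-2,6-diene-1,4-diol, via open-chain hydroxy-enal 6 (not isolated)
Conditions: (−)-Ipc2BOMe, allylmagnesium bromide, Et2O, 0 °C; then 5, −78 °C to rt; NaOH, H2O2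
Reagents that add atoms: allylmagnesium bromide, C=CC[Mg]Br
Why: Brown asymmetric allylboration of the aldehyde tautomer 6; the chair transition state of the (+)-α-pinene-derived reagent attacks the Si face (the sense it shows with benzaldehyde and enals) and sets C3 as S.

Step 4
Reactants: 7 (2Z,4S)-3-methylhepta-2,6-diene-1,4-diol
Product: 8 (1S)-1-[(2R,3S)-3-(hydroxymethyl)-2-methyloxiran-2-yl]but-3-en-1-ol
Conditions: VO(acac)2 (5 mol %), t-BuOOH (1.3 equiv), CH2Cl2, 0 °C
Reagents that add atoms: tert-butyl hydroperoxide, CC(C)(C)OO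
Why: Hydroxyl-directed vanadium epoxidation touches only the allylic alkene; with the Z geometry A(1,3) strain holds H3 in the alkene plane, so oxygen is delivered from the C3–OH face (threo), which sets C4 and C5, and the cis CH2OH can bind the same vanadium on that face.

Step 5
Reactants: 8 epoxy diol
Product: 9 bis(triethylsilyl) ether of 8: triethyl{[(2S,3S)-3-methyl-3-[(1S)-1-(triethylsilyloxy)but-3-en-1-yl]oxiran-2-yl]methoxy}silane
Conditions: Et3SiCl (2.5 equiv), imidazole, DMAP (cat.), CH2Cl2, 0 °C to rt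
Reagents that add atoms: chlorotriethylsilane, CC[Si](Cl)(CC)CC
Why: Standard silyl ether formation; the primary and the hindered secondary triethylsilyl ethers differ enough to be told apart in step 8.

Step 6
Reactants: 9 bis(triethylsilyl) ether
Product: 11 (3S)-3-[(2S,3S)-2-methyl-3-(triethylsilyloxymethyl)oxiran-2-yl]-3-(triethylsilyloxy)propanal, via ozonide 10 (not isolated)
Conditions: O3, CH2Cl2, −78 °C; then PPh3, −78 °C to rt
Reagents that add atoms: ozone, [O-][O+]=O
Why: Ozonolysis with reductive work-up cleaves the only C=C bond left, while the epoxide and silyl ethers are inert to ozone at −78 °C.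

Step 7
Reactants: 11 aldehyde; 12 ethyl 2-[bis(2,2,2-trifluoroethoxy)phosphoryl]propanoate
Product: 13 ethyl (2Z,5S)-2-methyl-5-[(2S,3S)-2-methyl-3-(triethylsilyloxymethyl)oxiran-2-yl]-5-(triethylsilyloxy)pent-2-enoate
Conditions: 12, KN(SiMe3)2, 18-crown-6, THF, −78 °C; then 11
Reagents that add atoms: none
Why: Still–Gennari variant of the Horner–Wadsworth–Emmons reaction: the electron-poor phosphonate under dissociating conditions eliminates under kinetic control to the Z trisubstituted enoate, the 1(10)Z geometry of the target.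

Step 8
Reactants: 13 Z-enoate
Product: 14 ethyl (2Z,5S)-5-[(2S,3R)-3-formyl-2-methyloxiran-2-yl]-2-methyl-5-(triethylsilyloxy)pent-2-enoate
Conditions: (COCl)2, DMSO, CH2Cl2, −78 to −35 °C; then Et3N, −78 to 0 °C
Reagents that add atoms: none
Why: Under Swern conditions a primary triethylsilyl ether is cleaved by the chlorosulfonium salt and oxidised in the same pot to the aldehyde (a known selective oxidation), while the hindered secondary silyl ether, the epoxide and the enoate stay.

Step 9
Reactants: 14 epoxy aldehyde; 3 (2E)-3-iodo-2-methylprop-2-en-1-ol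
Product: 15 ethyl (2Z,5S)-5-[(2S,3S)-3-[(1S,2E)-1,4-dihydroxy-3-methylbut-2-en-1-yl]-2-methyloxiran-2-yl]-2-methyl-5-(triethylsilyloxy)pent-2-enoate
Conditions: 3 (2 equiv), CrCl2 (4 equiv), NiCl2 (2 mol %), DMSO, rt
Reagents that add atoms: none
Why: Nozaki–Hiyama–Kishi coupling: the alkenylchromium adds to the aldehyde only (ester, epoxide and free OH tolerated) with retention of the E geometry, and polar Felkin–Anh attack anti to the epoxide C–O bond of the cis-epoxy aldehyde sets C6 as S.

Step 10
Reactants: 15 diol ester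
Product: 16 (2Z,5S)-5-[(2S,3S)-3-[(1S,2E)-1,4-dihydroxy-3-methylbut-2-en-1-yl]-2-methyloxiran-2-yl]-2-methyl-5-(triethylsilyloxy)pent-2-enoic acid
Conditions: Me3SnOH (6 equiv), 1,2-dichloroethane, 75 °C; aq. KF, then pH 4 buffer
Reagents that add atoms: trimethyltin hydroxide, C[Sn](C)(C)O
Why: Near-neutral ester hydrolysis with Me3SnOH generates no alkoxide at C6, so Payne migration of the neighbouring epoxide is avoided.

Step 11
Reactants: 16 seco acid
Product: 17 12-membered macrolactone (ester between C9 and O–C12; 1(10)Z; 7(11)E; 4,5-epoxide; 3-OSiEt3; 6-OH; 3S,4S,5S,6S)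
Conditions: PPh3, DIAD, toluene (0.002 M, slow addition of 16), 0 °C to rt
Reagents that add atoms: none
Why: Mitsunobu macrolactonisation activates the unhindered primary allylic C12–OH and the carboxylate closes the ring by SN2 attack at CH2, so the Z-enoic acid is never activated and cannot isomerise; the E geometry of C7=C11 rules out five-ring ether formation from C6–OH.

Step 12
Reactants: 17 hydroxy macrolactone
Product: 18 6-O-triethylsilyl ether of 17 (3S,4S,5S,6S)
Conditions: Et3SiOTf, 2,6-lutidine, CH2Cl2, −78 °C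
Reagents that add atoms: triethylsilyl trifluoromethanesulfonate, CC[Si](CC)(CC)OS(=O)(=O)C(F)(F)F
Why: Silyl triflate with a hindered base silylates the hindered secondary alcohol at low temperature without opening the epoxide, leaving the lactone as the only carbonyl group.

Step 13
Reactants: 18 bis-silylated macrolactone
Product: 20 (3S,4S,5S,6S,7S)-4,5-epoxy-3,6-bis(triethylsilyloxy)germacra-1(10)Z,11-dien-9-one, via macrocyclic enol ether 19 (not isolated)
Conditions: Cp2TiMe2 (3 equiv), toluene, 80 °C (dark); then 140 °C (sealed tube)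
Reagents that add atoms: dimethyltitanocene, C[Ti](C)(C1C=CC=C1)C1C=CC=C1
Why: Proposed new method: Petasis methylenation turns the lactone C=O into an exocyclic enol ether whose C8=C9–O–C12–C11=C7 array is an allyl vinyl ether held s-cis like the parent ester, so heating drives a [3,3] Claisen shift that forms C7–C8, the C9 ketone and the isopropenyl group and contracts the 12-membered oxacycle to the 10-membered carbocycle; C8 adds to the alkene face on which the tether (C5) lies while H6 eclipses the alkene (A(1,3) strain) and the C6 silyloxy group points away, which gives 7S; the closest known reactions are the Tebbe/Petasis methylenation–Claisen sequence of lactones and the Ireland–Claisen ring contraction of macrolactones.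

Step 14
Reactants: 20 (Z)-enone
Product: 21 (1R,3S,4S,5S,6S,7S,10R)-1,10:4,5-diepoxy-3,6-bis(triethylsilyloxy)germacr-11-en-9-one
Conditions: t-BuOOH, benzyltrimethylammonium hydroxide (cat.), THF, 0 °C
Reagents that add atoms: tert-butyl hydroperoxide, CC(C)(C)OO
Why: Weitz–Scheffer nucleophilic epoxidation attacks only the electron-poor enone (the isopropenyl group is inert) and the ring stops rotation of the intermediate enolate so the cis geometry is kept; attack on the outer face is expected to give the 1R,10R epoxide, though this facial call is the least secure in the route.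

Step 15
Reactants: 21 bis-silylated diepoxy ketone
Product: 22 (1R,3S,4R,5S,6S,7S,10R)-1,10:4,5-diepoxy-3,6-dihydroxygermacr-11-en-9-one
Conditions: HF·pyridine, pyridine, THF, 0 °C to rt
Reagents that add atoms: none
Why: Buffered fluoride desilylation removes both triethylsilyl ethers without the basic conditions that would start Payne rearrangement of the hydroxy epoxides.

Step 16
Reactants: 22 diol; 23 angelic acid, (2Z)-2-methylbut-2-enoic acid
Product: 24 target, (1R,3S,4R,5S,6S,7S,10R)-3,6-bis[(2Z)-2-methylbut-2-enoyloxy]-1,10:4,5-diepoxygermacr-11-en-9-one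
Conditions: 23 (4 equiv), 2,4,6-trichlorobenzoyl chloride, Et3N, toluene, rt; then 22, 80 °C
Reagents that add atoms: none
Why: Yamaguchi-type esterification through the mixed anhydride without DMAP is the known way to acylate hindered secondary alcohols with angelic acid without Z to E (angelate to tiglate) isomerisation, and it touches no stereocentre.

**Compound list**

1 | prop-2-yn-1-ol | C#CCO | starting material
2 | dimethylaluminium (2E)-3-(dimethylalumanyl)-2-methylprop-2-en-1-olate | C[Al](C)OC/C(C)=C/[Al](C)C | intermediate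
3 | (2E)-3-iodo-2-methylprop-2-en-1-ol | OC/C(C)=C/I | intermediate
4 | 3-methylfuran-2(5H)-one | CC1=CCOC1=O | starting material
5 | 3-methyl-2,5-dihydrofuran-2-ol (racemic at the acetal carbon) | CC1=CCOC1O | intermediate
6 | (2Z)-4-hydroxy-2-methylbut-2-enal | O=C/C(C)=C\CO | intermediate
7 | (2Z,4S)-3-methylhepta-2,6-diene-1,4-diol | C=CC[C@H](O)/C(C)=C\CO | intermediate
8 | (1S)-1-[(2R,3S)-3-(hydroxymethyl)-2-methyloxiran-2-yl]but-3-en-1-ol | C=CC[C@H](O)[C@@]1(C)O[C@H]1CO | intermediate
9 | bis(triethylsilyl) ether of 8 | C=CC[C@H](O[Si](CC)(CC)CC)[C@@]1(C)O[C@H]1CO[Si](CC)(CC)CC | intermediate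
10 | ozonide (1,2,4-trioxolane) of 9, epimers at the ozonide carbon | O1COOC1C[C@H](O[Si](CC)(CC)CC)[C@@]2(C)O[C@H]2CO[Si](CC)(CC)CC | intermediate
11 | (3S)-3-[(2S,3S)-2-methyl-3-(triethylsilyloxymethyl)oxiran-2-yl]-3-(triethylsilyloxy)propanal | O=CC[C@H](O[Si](CC)(CC)CC)[C@@]1(C)O[C@H]1CO[Si](CC)(CC)CC | intermediate
12 | ethyl 2-[bis(2,2,2-trifluoroethoxy)phosphoryl]propanoate (racemic) | CCOC(=O)C(C)P(=O)(OCC(F)(F)F)OCC(F)(F)F | starting material
13 | ethyl (2Z,5S)-2-methyl-5-[(2S,3S)-2-methyl-3-(triethylsilyloxymethyl)oxiran-2-yl]-5-(triethylsilyloxy)pent-2-enoate | CCOC(=O)/C(C)=C\C[C@H](O[Si](CC)(CC)CC)[C@@]1(C)O[C@H]1CO[Si](CC)(CC)CC | intermediate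
14 | ethyl (2Z,5S)-5-[(2S,3R)-3-formyl-2-methyloxiran-2-yl]-2-methyl-5-(triethylsilyloxy)pent-2-enoate | CCOC(=O)/C(C)=C\C[C@H](O[Si](CC)(CC)CC)[C@@]1(C)O[C@H]1C=O | intermediate
15 | ethyl (2Z,5S)-5-[(2S,3S)-3-[(1S,2E)-1,4-dihydroxy-3-methylbut-2-en-1-yl]-2-methyloxiran-2-yl]-2-methyl-5-(triethylsilyloxy)pent-2-enoate | CCOC(=O)/C(C)=C\C[C@H](O[Si](CC)(CC)CC)[C@@]1(C)O[C@H]1[C@@H](O)/C=C(\C)CO | intermediate
16 | carboxylic acid of 15 (seco acid) | OC(=O)/C(C)=C\C[C@H](O[Si](CC)(CC)CC)[C@@]1(C)O[C@H]1[C@@H](O)/C=C(\C)CO | intermediate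
17 | 12-membered macrolactone (C9 to O–C12; 1(10)Z; 7(11)E; 6-OH; 3S,4S,5S,6S) | C/C1=C/C[C@H](O[Si](CC)(CC)CC)[C@@]2(C)O[C@H]2[C@@H](O)/C=C(\C)COC1=O | intermediate
18 | 6-O-triethylsilyl ether of 17 | C/C1=C/C[C@H](O[Si](CC)(CC)CC)[C@@]2(C)O[C@H]2[C@@H](O[Si](CC)(CC)CC)/C=C(\C)COC1=O | intermediate
19 | 9-methylene cyclic enol ether from 18 | C/C1=C/C[C@H](O[Si](CC)(CC)CC)[C@@]2(C)O[C@H]2[C@@H](O[Si](CC)(CC)CC)/C=C(\C)COC1=C | intermediate
20 | (3S,4S,5S,6S,7S)-4,5-epoxy-3,6-bis(triethylsilyloxy)germacra-1(10)Z,11-dien-9-one | C=C(C)[C@@H]1CC(=O)/C(C)=C\C[C@H](O[Si](CC)(CC)CC)[C@@]2(C)O[C@H]2[C@H]1O[Si](CC)(CC)CC | intermediate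
21 | (1R,3S,4S,5S,6S,7S,10R)-1,10:4,5-diepoxy-3,6-bis(triethylsilyloxy)germacr-11-en-9-one | C=C(C)[C@@H]1CC(=O)[C@]2(C)O[C@@H]2C[C@H](O[Si](CC)(CC)CC)[C@@]2(C)O[C@H]2[C@H]1O[Si](CC)(CC)CC | intermediate
22 | (1R,3S,4R,5S,6S,7S,10R)-1,10:4,5-diepoxy-3,6-dihydroxygermacr-11-en-9-one | C=C(C)[C@@H]1CC(=O)[C@]2(C)O[C@@H]2C[C@H](O)[C@@]2(C)O[C@H]2[C@H]1O | intermediate
23 | angelic acid, (2Z)-2-methylbut-2-enoic acid | C/C=C(/C)C(=O)O | starting material
24 | CNP0217653.1, (1R,3S,4R,5S,6S,7S,10R)-3,6-bis[(2Z)-2-methylbut-2-enoyloxy]-1,10:4,5-diepoxygermacr-11-en-9-one | C=C(C)[C@@H]1CC(=O)[C@]2(C)O[C@@H]2C[C@H](OC(=O)/C(C)=C\C)[C@@]2(C)O[C@H]2[C@H]1OC(=O)/C(C)=C\C | target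

**Totals and risks**

Total step count: 16. Longest linear sequence: 15 steps (steps 2–16, from 4); step 1 is the one-step branch to 3.

Three steps most likely to fail:

Step 13 (methylenation and Claisen ring contraction). Either the hindered conjugated lactone resists methylenation or the transition state, tethered between C9 and C7, is too strained, in which case a 1,5-hydrogen shift in the 2-alkoxydiene could take over. The fallback sets out from 18 and comes back at 20. It moves to the tether pattern of the known macrolactone ester-enol Claisen contractions, where the ring links the two bond-forming ends. Opening 18 with LiCH2CO2t-Bu (THF, −78 °C, 1,2-addition at the lactone carbonyl) gives the open-chain tert-butyl β-keto ester F1 with C12–OH free. Heating F1 in toluene at 110 °C under high dilution forms an acylketene, which C12–OH traps to give the 14-membered β-keto lactone F2. Thermal Carroll rearrangement of F2 (xylene, 150 °C) joins C8 to C7, and decarboxylation of the β-keto acid then gives 20.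

Step 14 (face of the enone epoxidation). Ring conformation alone decides the face, and the stepwise mechanism could also leak to the trans epoxide. The fallback sets out from 20 and comes back at 21, and it replaces conformational control by reagent control followed by hydroxyl direction. Reduction with (R)-Me-CBS and BH3·SMe2 gives the (9S)-allylic alcohol F3. VO(acac)2 and t-BuOOH then epoxidise the Z-cycloalkenol cis to the hydroxyl (the preference known for 8- and 9-membered ring Z-allylic alcohols), giving the epoxy alcohol F4. Dess–Martin oxidation of F4 gives 21.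

Step 9 (C6 configuration in the chromium-mediated addition). Felkin–Anh control with alkenylchromium reagents is often modest. The fallback sets out from 14 and comes back at 15, and it sets C6 by reduction instead of addition. The crude coupling product, taken as the unwanted (6R)-epimer F5 or its mixture with 15, is acetylated at the primary C12–OH (AcCl, 2,4,6-collidine, −78 °C) to the 12-O-acetate F6. Dess–Martin oxidation gives the epoxy enone F7. Zn(BH4)2 (Et2O, −20 °C) reduces F7 through a chelate between the ketone and epoxide oxygens, with hydride arriving from the H5 side, to give the (6S)-alcohol acetate F8. Ethanolysis (K2CO3, EtOH) of F8 returns 15.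

**Further compounds**

F1 | step 13 | tert-butyl β-keto ester from ring opening of 18 (C12–OH free) | CC(C)(C)OC(=O)CC(=O)/C(C)=C\C[C@H](O[Si](CC)(CC)CC)[C@@]1(C)O[C@H]1[C@@H](O[Si](CC)(CC)CC)/C=C(\C)CO
F2 | step 13 | 14-membered β-keto lactone | O=C1CC(=O)/C(C)=C\C[C@H](O[Si](CC)(CC)CC)[C@@]2(C)O[C@H]2[C@@H](O[Si](CC)(CC)CC)/C=C(\C)CO1
F3 | step 14 | (3S,4S,5S,6S,7S,9S)-4,5-epoxy-3,6-bis(triethylsilyloxy)germacra-1(10)Z,11-dien-9-ol | C=C(C)[C@@H]1C[C@H](O)/C(C)=C\C[C@H](O[Si](CC)(CC)CC)[C@@]2(C)O[C@H]2[C@H]1O[Si](CC)(CC)CC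
F4 | step 14 | (1R,3S,4S,5S,6S,7S,9S,10S)-1,10:4,5-diepoxy-3,6-bis(triethylsilyloxy)germacr-11-en-9-ol | C=C(C)[C@@H]1C[C@H](O)[C@]2(C)O[C@@H]2C[C@H](O[Si](CC)(CC)CC)[C@@]2(C)O[C@H]2[C@H]1O[Si](CC)(CC)CC
F5 | step 9 | (6R)-epimer of 15 | CCOC(=O)/C(C)=C\C[C@H](O[Si](CC)(CC)CC)[C@@]1(C)O[C@H]1[C@H](O)/C=C(\C)CO
F6 | step 9 | 12-O-acetate of F5 | CCOC(=O)/C(C)=C\C[C@H](O[Si](CC)(CC)CC)[C@@]1(C)O[C@H]1[C@H](O)/C=C(\C)COC(C)=O
F7 | step 9 | 6-oxo compound (epoxy enone) from F6 | CCOC(=O)/C(C)=C\C[C@H](O[Si](CC)(CC)CC)[C@@]1(C)O[C@H]1C(=O)/C=C(\C)COC(C)=O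
F8 | step 9 | 12-O-acetate of 15 (6S) | CCOC(=O)/C(C)=C\C[C@H](O[Si](CC)(CC)CC)[C@@]1(C)O[C@H]1[C@@H](O)/C=C(\C)COC(C)=O
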